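**Retrosynthetic overview**
- Target ⇒ tribenzyl ester (final hydrogenolysis) ⇒ SN2 ester bond between the cesium carboxylate of 4‑benzyl (R)‑malate and the ω‑iodide of the dibenzyl lactone core.
- Lactone core ⇒ ester exchange, hydrogenation and Wittig chain extension from an anti aldehyde–butenolide and a C8 phosphonium salt.
- Key C–C bond (quaternary lactone carbon to CH(CO2R)): iminium‑catalysed vinylogous Mukaiyama–Michael addition of a 5‑silyloxy‑2‑furoate to ethyl 4‑oxobutenoate, setting both core stereocentres.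
- Silyloxyfuran ⇐ butyrolactone acid (selenoxide dehydrogenation, O‑silylation); malate block ⇐ (R)‑malic acid via its acetonide.
- Ring order: the only ring, the γ‑lactone, is present from the start (butyrolactone → furan → butenolide in the key step → saturated lactone; opened and re‑closed once in the saponification).

Assumption: the SMILES is read as (S) at the quaternary lactone carbon, (R) at the adjacent CH(CO2H) and (R) in the malate unit.

**Step 1**
Reactants: 1 5‑oxooxolane‑2‑carboxylic acid (racemic)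
Product: 2 methyl 5‑oxooxolane‑2‑carboxylate (racemic)
Conditions: MeI, K2CO3, DMF, rt
Reagents that add atoms: iodomethane, CI
Why: Carboxylate O‑alkylation (SN2) esterifies the acid without opening the lactone, and the stereocentre of 1 does not matter because it is erased in step 4.

**Step 2**
Reactants: 2 methyl 5‑oxooxolane‑2‑carboxylate
Product: 4 methyl 5‑oxo‑4‑(phenylselanyl)oxolane‑2‑carboxylate (cis/trans mixture), via lithium lactone enolate 3 (not isolated)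
Conditions: LiN(SiMe3)2 (1.05 equiv), THF, −78 °C; then PhSeBr, −78 °C
Reagents that add atoms: phenylselanyl bromide, Br[Se]c1ccccc1
Why: Kinetic enolization at the accessible lactone α‑CH2 (by analogy with pyroglutamate esters) followed by electrophilic α‑selenenylation; any selenide formed at the ester α‑carbon converges on the same furan 7.

**Step 3**
Reactants: 4 methyl 5‑oxo‑4‑(phenylselanyl)oxolane‑2‑carboxylate
Product: 6 methyl 5‑oxo‑2,5‑dihydrofuran‑2‑carboxylate, via selenoxide 5 (not isolated)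
Conditions: 30% H2O2, pyridine, CH2Cl2, 0 °C → rt
Reagents that add atoms: none
Why: Oxidation to the selenoxide and spontaneous syn‑elimination (selenoxide elimination) gives the endocyclic butenolide.

**Step 4**
Reactants: 6 methyl 5‑oxo‑2,5‑dihydrofuran‑2‑carboxylate
Product: 7 methyl 5‑[tri(propan‑2‑yl)silyloxy]furan‑2‑carboxylate
Conditions: TIPSOTf, Et3N, CH2Cl2, 0 °C
Reagents that add atoms: triisopropylsilyl trifluoromethanesulfonate, CC(C)[Si](OS(=O)(=O)C(F)(F)F)(C(C)C)C(C)C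
Why: Soft enolization of the doubly activated γ‑H and O‑silylation (silyl dienol ether formation) gives the aromatic 2‑silyloxyfuran, and double‑bond isomers of 6 give the same product.

**Step 5**
Reactants: 7 methyl 5‑[tri(propan‑2‑yl)silyloxy]furan‑2‑carboxylate; 8 ethyl (2E)‑4‑oxobut‑2‑enoate
Product: 9 methyl (2S)‑2‑[(2R)‑1‑ethoxy‑1,4‑dioxobutan‑2‑yl]‑5‑oxo‑2,5‑dihydrofuran‑2‑carboxylate
Conditions: (2S,5S)‑5‑benzyl‑2‑tert‑butyl‑3‑methylimidazolidin‑4‑one (20 mol%), TfOH (20 mol%), H2O (2 equiv), CHCl3, −20 °C; 8 in excess (2 equiv)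
Reagents that add atoms: none
Why: Iminium‑catalysed vinylogous Mukaiyama–Michael addition in which the benzyl group shields one face of the (E)‑iminium ion of 8, so C5 of furan 7 bonds to the β‑carbon from the open face to give the (R)‑CH centre (the same facial sense as heteroarene additions to enals with this amine, CO2Et standing in place of the β‑alkyl group), while the triflate salt in CHCl3 is expected to favour the open transition state that gives the anti (2S,1′R) diastereomer with the (S) quaternary carbon.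

**Step 6**
Reactants: 10 8‑bromooctan‑1‑ol
Product: 11 {[(8‑bromooctyl)oxy]methyl}benzene
Conditions: benzyl 2,2,2‑trichloroacetimidate (1.3 equiv), TfOH (5 mol%), CH2Cl2/cyclohexane, 0 °C → rt
Reagents that add atoms: benzyl 2,2,2‑trichloroacetimidate, N=C(OCc1ccccc1)C(Cl)(Cl)Cl
Why: Acid‑catalysed imidate benzylation protects the alcohol without base, so the primary bromide is untouched.

**Step 7**
Reactants: 11 {[(8‑bromooctyl)oxy]methyl}benzene
Product: 12 [8‑(benzyloxy)octyl]triphenylphosphonium bromide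
Conditions: PPh3 (1.1 equiv), MeCN, reflux
Reagents that add atoms: triphenylphosphine, c1ccc(cc1)P(c1ccccc1)c1ccccc1
Why: SN2 quaternization of PPh3 by the primary bromide gives the Wittig salt.

**Step 8**
Reactants: 9 methyl (2S)‑2‑[(2R)‑1‑ethoxy‑1,4‑dioxobutan‑2‑yl]‑5‑oxo‑2,5‑dihydrofuran‑2‑carboxylate; 12 [8‑(benzyloxy)octyl]triphenylphosphonium bromide
Product: 14 methyl (2S)‑2‑[(2R,4Z)‑12‑(benzyloxy)‑1‑ethoxy‑1‑oxododec‑4‑en‑2‑yl]‑5‑oxo‑2,5‑dihydrofuran‑2‑carboxylate, via phosphorus ylide 13 (not isolated)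
Conditions: 12 (1.3 equiv), KN(SiMe3)2 (1.2 equiv), THF, −78 → 0 °C; then 9, −78 → −20 °C
Reagents that add atoms: none
Why: Wittig olefination with a non‑stabilized ylide is fast at the aldehyde at low temperature (Z‑alkene, geometry irrelevant) and spares the esters and butenolide, and keeping base below the amount of salt avoids enolization next to the CH(CO2Et) centre.

**Step 9**
Reactants: 14 methyl (2S)‑2‑[(2R,4Z)‑12‑(benzyloxy)‑1‑ethoxy‑1‑oxododec‑4‑en‑2‑yl]‑5‑oxo‑2,5‑dihydrofuran‑2‑carboxylate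
Product: 15 methyl (2S)‑2‑[(2R)‑1‑ethoxy‑12‑hydroxy‑1‑oxododecan‑2‑yl]‑5‑oxooxolane‑2‑carboxylate
Conditions: H2 (3 atm), 10% Pd/C, EtOAc/EtOH, rt
Reagents that add atoms: none
Why: Heterogeneous catalytic hydrogenation saturates both C=C bonds and hydrogenolyses the benzyl ether in one operation without touching either stereocentre.

**Step 10**
Reactants: 15 methyl (2S)‑2‑[(2R)‑1‑ethoxy‑12‑hydroxy‑1‑oxododecan‑2‑yl]‑5‑oxooxolane‑2‑carboxylate
Product: 17 (2S)‑2‑[(1R)‑1‑carboxy‑11‑hydroxyundecyl]‑5‑oxooxolane‑2‑carboxylic acid, via trilithium tricarboxylate 16 (not isolated)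
Conditions: LiOH·H2O (6 equiv), THF/H2O, 0 °C → rt; then 2 M HCl to pH 1, rt
Reagents that add atoms: lithium hydroxide, [Li+].[OH-]
Why: Saponification of both esters and the lactone gives the tricarboxylate, and acidification re‑closes the tertiary γ‑hydroxy acid to the five‑membered lactone (lactonization); the quaternary centre cannot epimerize and the CH centre is protected once it is a carboxylate.

**Step 11**
Reactants: 17 (2S)‑2‑[(1R)‑1‑carboxy‑11‑hydroxyundecyl]‑5‑oxooxolane‑2‑carboxylic acid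
Product: 18 benzyl (2S)‑2‑[(2R)‑1‑(benzyloxy)‑12‑hydroxy‑1‑oxododecan‑2‑yl]‑5‑oxooxolane‑2‑carboxylate
Conditions: BnBr (2.5 equiv), KHCO3 (3 equiv), DMF, rt
Reagents that add atoms: benzyl bromide, BrCc1ccccc1
Why: Chemoselective carboxylate alkylation (SN2) under bicarbonate installs hydrogenolysable esters while the primary alcohol and the lactone stay intact.

**Step 12**
Reactants: 18 benzyl (2S)‑2‑[(2R)‑1‑(benzyloxy)‑12‑hydroxy‑1‑oxododecan‑2‑yl]‑5‑oxooxolane‑2‑carboxylate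
Product: 19 benzyl (2S)‑2‑[(2R)‑1‑(benzyloxy)‑12‑iodo‑1‑oxododecan‑2‑yl]‑5‑oxooxolane‑2‑carboxylate
Conditions: I2, PPh3, imidazole, CH2Cl2, 0 °C → rt
Reagents that add atoms: iodine, II
Why: Appel iodination turns the primary alcohol into an SN2‑active iodide under essentially neutral conditions.

**Step 13**
Reactants: 20 (2R)‑2‑hydroxybutanedioic acid ((R)‑malic acid)
Product: 21 2‑[(4R)‑2,2‑dimethyl‑5‑oxo‑1,3‑dioxolan‑4‑yl]acetic acid
Conditions: 2,2‑dimethoxypropane, p‑TsOH·H2O (cat.), rt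
Reagents that add atoms: 2,2‑dimethoxypropane, COC(C)(C)OC
Why: Acid‑catalysed acetonide (dioxolanone) formation ties up the α‑hydroxy acid pair in a five‑membered ring and leaves only the β‑carboxyl free, with the stereocentre untouched.

**Step 14**
Reactants: 21 2‑[(4R)‑2,2‑dimethyl‑5‑oxo‑1,3‑dioxolan‑4‑yl]acetic acid
Product: 22 benzyl 2‑[(4R)‑2,2‑dimethyl‑5‑oxo‑1,3‑dioxolan‑4‑yl]acetate
Conditions: BnBr, KHCO3, DMF, rt
Reagents that add atoms: benzyl bromide, BrCc1ccccc1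
Why: Carboxylate alkylation (SN2) gives the β‑benzyl ester without disturbing the dioxolanone.

**Step 15**
Reactants: 22 benzyl 2‑[(4R)‑2,2‑dimethyl‑5‑oxo‑1,3‑dioxolan‑4‑yl]acetate
Product: 23 (2R)‑4‑(benzyloxy)‑2‑hydroxy‑4‑oxobutanoic acid
Conditions: 1 M HCl, THF, rt
Reagents that add atoms: water, O
Why: Mild acidic hydrolysis of the activated dioxolanone frees the α‑hydroxy acid while the benzyl ester survives.

**Step 16**
Reactants: 19 benzyl (2S)‑2‑[(2R)‑1‑(benzyloxy)‑12‑iodo‑1‑oxododecan‑2‑yl]‑5‑oxooxolane‑2‑carboxylate; 23 (2R)‑4‑(benzyloxy)‑2‑hydroxy‑4‑oxobutanoic acid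
Product: 25 4‑benzyl 1‑{(11R)‑12‑(benzyloxy)‑11‑[(2S)‑2‑[(benzyloxy)carbonyl]‑5‑oxooxolan‑2‑yl]‑12‑oxododecyl} (2R)‑2‑hydroxybutanedioate, via cesium carboxylate 24 (not isolated)
Conditions: 23 (1.5 equiv), Cs2CO3 (0.75 equiv), DMF, rt; then 19, rt → 40 °C
Reagents that add atoms: none
Why: SN2 esterification in which the cesium carboxylate alkylates the primary iodide far faster than the free secondary OH could react, so no OH protection is needed and the malate stereocentre is not involved.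

**Step 17**
Reactants: 25 4‑benzyl 1‑{(11R)‑12‑(benzyloxy)‑11‑[(2S)‑2‑[(benzyloxy)carbonyl]‑5‑oxooxolan‑2‑yl]‑12‑oxododecyl} (2R)‑2‑hydroxybutanedioate
Product: 26 (2S)‑2‑[(1R)‑1‑carboxy‑11‑{[(2R)‑3‑carboxy‑2‑hydroxypropanoyl]oxy}undecyl]‑5‑oxooxolane‑2‑carboxylic acid (CNP0457473.2)
Conditions: H2 (1 atm), 10% Pd/C, EtOAc, rt
Reagents that add atoms: none
Why: Catalytic hydrogenolysis of the three benzyl esters under neutral conditions frees the triacid without touching the malate ester link, the lactone or any stereocentre.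

**Compound list**
1 | 5‑oxooxolane‑2‑carboxylic acid (racemic) | O=C(O)C1CCC(=O)O1 | starting material
2 | methyl 5‑oxooxolane‑2‑carboxylate (racemic) | COC(=O)C1CCC(=O)O1 | intermediate
3 | lithium 5‑(methoxycarbonyl)‑4,5‑dihydrofuran‑2‑olate (lactone enolate) | COC(=O)C1CC=C([O-])O1.[Li+] | intermediate
4 | methyl 5‑oxo‑4‑(phenylselanyl)oxolane‑2‑carboxylate (cis/trans mixture) | COC(=O)C1CC([Se]c2ccccc2)C(=O)O1 | intermediate
5 | methyl 5‑oxo‑4‑(phenylseleninyl)oxolane‑2‑carboxylate (selenoxide) | COC(=O)C1CC([Se](=O)c2ccccc2)C(=O)O1 | intermediate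
6 | methyl 5‑oxo‑2,5‑dihydrofuran‑2‑carboxylate | COC(=O)C1C=CC(=O)O1 | intermediate
7 | methyl 5‑[tri(propan‑2‑yl)silyloxy]furan‑2‑carboxylate | COC(=O)c1ccc(O[Si](C(C)C)(C(C)C)C(C)C)o1 | intermediate
8 | ethyl (2E)‑4‑oxobut‑2‑enoate | CCOC(=O)/C=C/C=O | starting material
9 | methyl (2S)‑2‑[(2R)‑1‑ethoxy‑1,4‑dioxobutan‑2‑yl]‑5‑oxo‑2,5‑dihydrofuran‑2‑carboxylate | O=CC[C@@H](C(=O)OCC)[C@]1(C(=O)OC)C=CC(=O)O1 | intermediate
10 | 8‑bromooctan‑1‑ol | OCCCCCCCCBr | starting material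
11 | {[(8‑bromooctyl)oxy]methyl}benzene | BrCCCCCCCCOCc1ccccc1 | intermediate
12 | [8‑(benzyloxy)octyl]triphenylphosphonium bromide | [Br-].c1ccc(cc1)COCCCCCCCC[P+](c1ccccc1)(c1ccccc1)c1ccccc1 | intermediate
13 | [8‑(benzyloxy)octylidene]triphenylphosphorane (ylide) | c1ccc(cc1)COCCCCCCCC=P(c1ccccc1)(c1ccccc1)c1ccccc1 | intermediate
14 | methyl (2S)‑2‑[(2R,4Z)‑12‑(benzyloxy)‑1‑ethoxy‑1‑oxododec‑4‑en‑2‑yl]‑5‑oxo‑2,5‑dihydrofuran‑2‑carboxylate | c1ccc(cc1)COCCCCCCC/C=C\C[C@@H](C(=O)OCC)[C@]1(C(=O)OC)C=CC(=O)O1 | intermediate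
15 | methyl (2S)‑2‑[(2R)‑1‑ethoxy‑12‑hydroxy‑1‑oxododecan‑2‑yl]‑5‑oxooxolane‑2‑carboxylate | OCCCCCCCCCC[C@@H](C(=O)OCC)[C@]1(C(=O)OC)CCC(=O)O1 | intermediate
16 | trilithium (3S,4R)‑3,14‑dihydroxytetradecane‑1,3,4‑tricarboxylate | OCCCCCCCCCC[C@@H](C(=O)[O-])[C@](O)(C(=O)[O-])CCC(=O)[O-].[Li+].[Li+].[Li+] | intermediate
17 | (2S)‑2‑[(1R)‑1‑carboxy‑11‑hydroxyundecyl]‑5‑oxooxolane‑2‑carboxylic acid | OCCCCCCCCCC[C@@H](C(=O)O)[C@]1(C(=O)O)CCC(=O)O1 | intermediate
18 | benzyl (2S)‑2‑[(2R)‑1‑(benzyloxy)‑12‑hydroxy‑1‑oxododecan‑2‑yl]‑5‑oxooxolane‑2‑carboxylate | OCCCCCCCCCC[C@@H](C(=O)OCc1ccccc1)[C@]1(C(=O)OCc2ccccc2)CCC(=O)O1 | intermediate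
19 | benzyl (2S)‑2‑[(2R)‑1‑(benzyloxy)‑12‑iodo‑1‑oxododecan‑2‑yl]‑5‑oxooxolane‑2‑carboxylate | ICCCCCCCCCC[C@@H](C(=O)OCc1ccccc1)[C@]1(C(=O)OCc2ccccc2)CCC(=O)O1 | intermediate
20 | (2R)‑2‑hydroxybutanedioic acid ((R)‑malic acid) | O=C(O)C[C@@H](O)C(=O)O | starting material
21 | 2‑[(4R)‑2,2‑dimethyl‑5‑oxo‑1,3‑dioxolan‑4‑yl]acetic acid | CC1(C)O[C@H](CC(=O)O)C(=O)O1 | intermediate
22 | benzyl 2‑[(4R)‑2,2‑dimethyl‑5‑oxo‑1,3‑dioxolan‑4‑yl]acetate | CC1(C)O[C@H](CC(=O)OCc2ccccc2)C(=O)O1 | intermediate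
23 | (2R)‑4‑(benzyloxy)‑2‑hydroxy‑4‑oxobutanoic acid | O=C(OCc1ccccc1)C[C@@H](O)C(=O)O | intermediate
24 | cesium (2R)‑4‑(benzyloxy)‑2‑hydroxy‑4‑oxobutanoate | O=C(OCc1ccccc1)C[C@@H](O)C(=O)[O-].[Cs+] | intermediate
25 | 4‑benzyl 1‑{(11R)‑12‑(benzyloxy)‑11‑[(2S)‑2‑[(benzyloxy)carbonyl]‑5‑oxooxolan‑2‑yl]‑12‑oxododecyl} (2R)‑2‑hydroxybutanedioate | O=C(OCc1ccccc1)C[C@@H](O)C(=O)OCCCCCCCCCC[C@@H](C(=O)OCc1ccccc1)[C@]1(C(=O)OCc2ccccc2)CCC(=O)O1 | intermediate
26 | (2S)‑2‑[(1R)‑1‑carboxy‑11‑{[(2R)‑3‑carboxy‑2‑hydroxypropanoyl]oxy}undecyl]‑5‑oxooxolane‑2‑carboxylic acid | O=C(O)C[C@@H](O)C(=O)OCCCCCCCCCC[C@@H](C(=O)O)[C@]1(C(=O)O)CCC(=O)O1 | target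

**Totals**
Total steps: 17. Longest linear sequence: 12 steps (steps 1, 2, 3, 4, 5, 8, 9, 10, 11, 12, 16, 17).

**Steps most likely to fail, with fallbacks**

Step 5 (anti selectivity and ee of the organocatalytic Mukaiyama–Michael addition; the anti outcome depends on acid co‑catalyst, solvent and ester size). The fallback sets out from 7 and returns at 9, replacing iminium catalysis by chelate‑controlled Lewis acid catalysis. Furan 7 is added to the imide ethyl (2E)‑4‑oxo‑4‑(2‑oxo‑1,3‑oxazolidin‑3‑yl)but‑2‑enoate F1 (from commercial ethyl fumaroyl chloride and 2‑oxazolidinone, Et3N, DMAP). The catalyst is Cu(OTf)2 (10 mol%) with 2,2′‑(propane‑2,2‑diyl)bis[(4R)‑4‑tert‑butyl‑4,5‑dihydro‑1,3‑oxazole] and (CF3)2CHOH in CH2Cl2 at −78 °C. Two‑point binding of the imide to divalent copper fixes the s‑cis acceptor, and silyloxyfuran additions to such chelated imides are strongly anti‑selective, giving ethyl (2R)‑2‑[(2S)‑2‑(methoxycarbonyl)‑5‑oxo‑2,5‑dihydrofuran‑2‑yl]‑4‑oxo‑4‑(2‑oxo‑1,3‑oxazolidin‑3‑yl)butanoate F2. The (R,R) ligand is my prediction from the square‑planar chelate model; it is not certain, so the configuration of F2 must be checked and the antipodal ligand used if it is opposite. LiSEt (EtSH, n‑BuLi, THF, 0 °C) converts F2 into the thioester ethyl (2R)‑4‑(ethylsulfanyl)‑2‑[(2S)‑2‑(methoxycarbonyl)‑5‑oxo‑2,5‑dihydrofuran‑2‑yl]‑4‑oxobutanoate F3. Fukuyama reduction (Et3SiH, 10% Pd/C, acetone, rt) then gives aldehyde 9; any material whose ring C=C is also reduced converges at 15.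

Step 8 (Wittig on the base‑sensitive aldehyde 9: enolization, retro‑Michael cleavage or ylide addition to the butenolide). The fallback sets out from 9 and returns at 15, attaching the chain by cross‑metathesis instead of a basic ylide. Non‑basic methylenation of 9 (Zn, CH2Br2, TiCl4, THF/CH2Cl2, 0 °C) gives ethyl (2R)‑2‑[(2S)‑2‑(methoxycarbonyl)‑5‑oxo‑2,5‑dihydrofuran‑2‑yl]pent‑4‑enoate F4. Cross‑metathesis with [(non‑8‑en‑1‑yloxy)methyl]benzene F5 (from non‑8‑en‑1‑ol, NaH, BnBr) uses the second‑generation Grubbs catalyst RuCl2(=CHPh)(PCy3)(H2IMes) in CH2Cl2 at 40 °C; the electron‑poor ring alkene does not take part. The product is mainly methyl (2S)‑2‑[(2R,4E)‑12‑(benzyloxy)‑1‑ethoxy‑1‑oxododec‑4‑en‑2‑yl]‑5‑oxo‑2,5‑dihydrofuran‑2‑carboxylate F6 (geometry irrelevant), which is hydrogenated under the conditions of step 9 to 15.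

Step 2 (regiochemistry and over‑reaction in the enolate selenenylation, and the sensitivity of butenolide 6). The fallback sets out from 2 and returns at 7, replacing enolate chemistry by radical halogenation and elimination. Bromination of 2 at the captodative C–H (NBS, (PhCO2)2, PhCF3, reflux) gives methyl 2‑bromo‑5‑oxooxolane‑2‑carboxylate F7. Et3N in CH2Cl2 at 0 °C eliminates HBr to the enol lactone methyl 5‑oxo‑4,5‑dihydrofuran‑2‑carboxylate F8, which is silylated under the conditions of step 4 (TIPSOTf, Et3N) to give 7 directly.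

**Further compounds**
F1 | step 5 | ethyl (2E)‑4‑oxo‑4‑(2‑oxo‑1,3‑oxazolidin‑3‑yl)but‑2‑enoate | CCOC(=O)/C=C/C(=O)N1CCOC1=O
F2 | step 5 | ethyl (2R)‑2‑[(2S)‑2‑(methoxycarbonyl)‑5‑oxo‑2,5‑dihydrofuran‑2‑yl]‑4‑oxo‑4‑(2‑oxo‑1,3‑oxazolidin‑3‑yl)butanoate | O=C(C[C@@H](C(=O)OCC)[C@]1(C(=O)OC)C=CC(=O)O1)N1CCOC1=O
F3 | step 5 | ethyl (2R)‑4‑(ethylsulfanyl)‑2‑[(2S)‑2‑(methoxycarbonyl)‑5‑oxo‑2,5‑dihydrofuran‑2‑yl]‑4‑oxobutanoate | CCSC(=O)C[C@@H](C(=O)OCC)[C@]1(C(=O)OC)C=CC(=O)O1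
F4 | step 8 | ethyl (2R)‑2‑[(2S)‑2‑(methoxycarbonyl)‑5‑oxo‑2,5‑dihydrofuran‑2‑yl]pent‑4‑enoate | C=CC[C@@H](C(=O)OCC)[C@]1(C(=O)OC)C=CC(=O)O1
F5 | step 8 | [(non‑8‑en‑1‑yloxy)methyl]benzene | C=CCCCCCCCOCc1ccccc1
F6 | step 8 | methyl (2S)‑2‑[(2R,4E)‑12‑(benzyloxy)‑1‑ethoxy‑1‑oxododec‑4‑en‑2‑yl]‑5‑oxo‑2,5‑dihydrofuran‑2‑carboxylate | c1ccc(cc1)COCCCCCCC/C=C/C[C@@H](C(=O)OCC)[C@]1(C(=O)OC)C=CC(=O)O1
F7 | step 2 | methyl 2‑bromo‑5‑oxooxolane‑2‑carboxylate | COC(=O)C1(Br)CCC(=O)O1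
F8 | step 2 | methyl 5‑oxo‑4,5‑dihydrofuran‑2‑carboxylate | COC(=O)C1=CCC(=O)O1
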